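## Structural features

Arthonioic acid is a depside: two benzene rings, ring A and ring B, share no ring bond and are joined only by an aryl ester between the carboxyl carbon on C1 of ring A and the oxygen on C4' of ring B. Both rings carry the same 1,2,4,6 pattern. Ring A has the ester carbonyl on C1, free hydroxyls on C2 and C4 and a 2-oxoheptyl chain on C6. Ring B has a free carboxylic acid on C1', a methyl ether on C2', the depside oxygen on C4' and a second 2-oxoheptyl chain on C6'. There is no stereocentre, so none stand next to each other and none can be scrambled. The fragile groups are the aryl ester (opened by hydroxide, alkoxide or thiolate), the electron-rich rings, and the two enolisable benzyl ketones; each ketone sits ortho to a carboxyl derivative and can close to a 3-pentylisocoumarin by enol lactonisation under acid or on carboxyl activation. The real difficulty is ring B: its two oxygens must be told apart, and the adjacent carbons C1' and C6' must receive substituents at different oxidation levels (aryl carboxyl against CH2–ketone); joining a doubly ortho-substituted benzoic acid to a phenol and unmasking everything under near-neutral conditions comes second. The key step exploits the ortho pair C1' (carboxyl carbon) and C6' (side-chain CH2) with the C2' methoxy group beside C1': an aryne spanning C1'–C6' with that methoxy group next to the triple bond takes up a malonate so that the migrating ester lands on C1' and the CH2 on C6'.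

## Logic of the disconnections

**28 to 27 to 26.** The last bonds cut are the three O–benzyl bonds of 27 (two ring A ethers, the ring B ester) and, one step earlier, the two ketal C–O bonds of 26. The reason is that 28 holds a free keto acid and an aryl ester and tolerates neither base nor strong acid, so the final operation must be neutral. The gain is that every earlier step may rely on benzyl and ketal protection. The demand is that no catalyst poison remains at the end and that the ketal comes off without the ring A enol attacking the aryl ester.

**26 to 25 and 19.** The C(=O)–O bond between the rings is cut. It is the only bond linking the halves, so the cut is fully convergent and gives two monocyclic pieces of similar size. The forward step must acylate a phenol with a doubly ortho-substituted acid, so the ring A ketone in 25 is masked (an activated acid next to a free ketone would lactonise) and the C4' hydroxyl must be the only free nucleophile in 19.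

**19 to 18 to 15 and 16.** The bond between the ring B ketone carbon and its pentyl group is cut to an acyl sulfur derivative 15 and the organozinc 17 made from 16. A thioester is chosen because it couples under palladium catalysis while the benzyl ester in the same molecule stays untouched. The 4-methoxybenzyl ether of 18 is cleaved afterwards, so that no free phenol meets the organometallic. The demand is an acid-labile ether that can be removed without harming the benzyl ester or the new ketone.

**15 to 14 to 13.** No skeletal bond is cut here. The two benzyl esters of 13 are differentiated by hindrance alone: the arylacetate is open, the benzoate is flanked by two ortho substituents. The forward saponification must stop after one ester.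

**13 to 10 and 11 (through 12).** The C6'–CH2 bond and the C1'–C(=O) bond are cut together. This removes both carbon substituents of ring B in one stroke and leaves an arene with only heteroatom substituents plus a three-carbon diester. The forward step must control where the nucleophile adds to the unsymmetrical aryne 12 and must favour insertion over simple arylation of 11.

**10 to 8 to 6 to 3 to 2 to 1.** The O–S bond, then the C2–Si bond, then the O-protecting groups are cut back to the symmetric diol 1. The silicon is placed by directed metalation, which needs one unambiguous site. A benzylic ether on the third oxygen would be a second director of about the same strength as the methyl ether, so 3 carries a bulky, non-coordinating silyl ether during the metalation; in 6 it is exchanged for the fluoride-stable 4-methoxybenzyl ether of 8. The carbamate is a secondary one so that it can be removed by mild elimination in the same flask as the sulfonylation. The price is one statistical mono-protection of 1.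

**25 to 24 to 23 to 21 and 22; 21 to 20.** In ring A the bond between the benzylic CH2 and the ketone carbon is cut, back to the ortho-methyl ester 21 and the acyl donor 22. The ortho ester makes the methyl group acidic, and 20 already holds the complete ring A substitution pattern. The forward sequence must mask the ketone before the hindered ester is hydrolysed.

## Other disconnections considered

**Alternative 1:** The cut runs through ring B itself: the C1'–C2' and C5'–C6' bonds are broken.
- Pieces: the diene A3, 1,1-dimethoxy-3-(trimethylsilyloxy)buta-1,3-diene (C2' to C5' with both ring oxygens), and the benzyl alkynoate A2, benzyl 4-(2-pentyl-1,3-dioxolan-2-yl)but-2-ynoate (C1', C6', the ester and the masked side chain).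
- Forward key step: a thermal [4+2] cycloaddition, then loss of one methoxy group and of the silyl group on mildly acidic work-up, which aromatises the adduct to the phenol A1, benzyl 4-hydroxy-2-methoxy-6-[(2-pentyl-1,3-dioxolan-2-yl)methyl]benzoate.
- In its favour: the polarity of diene and ynoate places the ester carbon between methoxy group and side chain. The C4' hydroxyl arrives free and the C2' oxygen already methylated, so no statistical mono-protection, no ether exchange and no late ether cleavage are needed. The side chain enters at the ketone oxidation level, so the ester-to-thioester-to-ketone sequence disappears.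
- Against it here: A2 has a CH2 group between an alkyne and a ketal, and its ketone precursor should isomerise readily to an allene. A beta-alkyl ynoate is a sluggish, hindered dienophile that should need prolonged heating, which the moisture-sensitive A3 tolerates poorly. The aromatising acid must spare the dioxolane.
- Comparison: on structure the two plans are equal, since each lets the polarity of a reactive partner fix the ring B pattern. On mechanism the aryne insertion should run at room temperature, whereas the cycloaddition needs heat and a hindered bond formation at C6'. On step economy the alternative is the better plan for ring B: about five operations should reach A1, against ten to reach 19.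

**Alternative 2:** The cut removes both bonds at the depside carbonyl carbon, C1–C(=O) on ring A and C(=O)–O on C4'.
- Forward key step: a palladium-catalysed aryloxycarbonylation with a wide-bite-angle diphosphine that unites the ring A aryl iodide A5, carbon monoxide A6 and the phenol A1 to the fully protected depside A4.
- In its favour: no hindered ring A benzoic acid is ever made, so the forcing saponification of step 14 and the carboxyl activation next to a ketal both vanish. On these two points the alternative is the better plan. On the number of steps for the ring A partner it should be about equal.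
- Against it here: A5 is electron-rich and its iodine is flanked by a benzyloxy group and a branched CH2 group, so oxidative addition should be slow. The acylpalladium must be captured by an electron-poor, weakly nucleophilic phenoxide. Hydrodehalogenation and direct C–O coupling without insertion of A6 compete. The regioselective iodination needed to make A5 is itself uncertain.
- Comparison: on structure this plan addresses only the bond between the rings and still needs a ring B phenol, which the chosen key step or Alternative 1 would have to supply; it complements the aryne insertion and does not replace it. On mechanism the chosen esterification is a plain acyl transfer with predictable side reactions, the carbonylation a three-component catalytic cycle on a hindered substrate.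

**Alternative 3:** The cut opens ring A at its C1–C6 bond.
- Forward key step: the open-chain aryl 3,5,7-trioxo ester A8, already attached to the C4' oxygen of ring B and with its remote C9 ketone masked as a dioxolane, is treated with a tertiary amine base. Chain C2 adds to the C7 ketone, and dehydration and enolisation give the benzene ring of A7, the bis-dioxolane benzyl ester of the target.
- In its favour: ring A is born with both hydroxyls free, so it needs no benzyl ethers and the final hydrogenolysis has one benzyl group to remove. The bond between the rings is made at the acyclic stage, so the esterification of a hindered acid is avoided. On protecting-group economy and on that esterification the alternative is the better plan.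
- Against it here: in an aryl ester the phenoxide is a good leaving group. Claisen-type closure of chain C6 onto C1 and elimination to an acylketene should compete with the aldol, and either pathway would expel the ring B phenol A1. The ketal beta to the C7 ketone can open by beta-elimination under base. The polycarbonyl chain of A8 needs a multi-step assembly and careful handling.
- Comparison: on structure it solves ring A and the depside bond but not ring B, for which A1 is still required. On mechanism it trades four robust steps from 20 (benzylation, lateral acylation, ketalisation, saponification) for one elegant but branch-prone cyclisation. On step economy it should be about equal once the assembly of A8 is counted.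

Key step: step 6

Remark on the chemistry: 20 and 22 are treated as catalogue compounds (22 would otherwise cost one step from hexanoyl chloride); PMB = 4-methoxybenzyl, TIPS = triisopropylsilyl, TBS = tert-butyldimethylsilyl, TMS = trimethylsilyl, Bn = benzyl.

## Route

Step 1
Reactants: 1 5-methoxyresorcinol
Product: 2 3-methoxy-5-(triisopropylsilyloxy)phenol
Conditions: TIPSCl (1.0 equiv), imidazole (2 equiv), DMF, 0 °C to rt
Reagents that add atoms: triisopropylsilyl chloride, CC(C)[Si](Cl)(C(C)C)C(C)C
Why: Statistical mono-silylation of a symmetric diphenol (silyl ether formation); the bulky, non-coordinating silyl ether is chosen because it will shield its two neighbouring ring positions in step 3, and unreacted 1 and the bis-silyl ether can be separated and recycled.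

Step 2
Reactants: 2 3-methoxy-5-(triisopropylsilyloxy)phenol
Product: 3 3-methoxy-5-(triisopropylsilyloxy)phenyl N-isopropylcarbamate
Conditions: i-PrNCO (1.5 equiv), Et3N (0.2 equiv), CH2Cl2, rt
Reagents that add atoms: isopropyl isocyanate, CC(C)N=C=O
Why: Base-catalysed addition of a phenol to an isocyanate gives the secondary O-aryl carbamate, a strong metalation director that can later be removed by mild elimination.

Step 3
Reactants: 3 3-methoxy-5-(triisopropylsilyloxy)phenyl N-isopropylcarbamate
Product: 6 3-methoxy-5-(triisopropylsilyloxy)-2-(trimethylsilyl)phenyl N-isopropylcarbamate, via N-silyl carbamate 4 (not isolated), via N-silyl arylsilane 5 (not isolated)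
Conditions: TBSOTf (1.1 equiv), TMEDA (1.1 equiv), Et2O, 0 °C to rt; then TMEDA (2 equiv), n-BuLi (2 equiv), −78 °C; Me3SiCl (3 equiv), −78 °C to rt; aq. NaHSO4
Reagents that add atoms: chlorotrimethylsilane, C[Si](C)(C)Cl
Why: Directed ortho-metalation of an O-aryl carbamate after in-situ N-silylation; lithiation should take place at C2, the only position flanked by two coordinating groups (carbamate and methoxy), because C4 and C6 lie beside the bulky, poorly coordinating silyl ether. Silylation at −78 °C outruns the anionic ortho-Fries shift, and the N–Si bond is lost in the aqueous work-up.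

Step 4
Reactants: 6 3-methoxy-5-(triisopropylsilyloxy)-2-(trimethylsilyl)phenyl N-isopropylcarbamate
Product: 8 3-methoxy-5-(4-methoxybenzyloxy)-2-(trimethylsilyl)phenyl N-isopropylcarbamate, via ammonium phenoxide 7 (not isolated)
Conditions: TBAF (1.05 equiv), THF, 0 °C, 10 min; then PMBCl (1.3 equiv), DMF, 0 °C to rt
Reagents that add atoms: 4-methoxybenzyl chloride, COc1ccc(CCl)cc1
Why: Fluoride cleavage of the aryl silyl ether followed by Williamson alkylation of the ammonium phenoxide in the same flask; O–Si cleavage is much faster than attack on the aryl–SiMe3 bond at 0 °C, and the ether installed here is inert to fluoride in step 6.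

Step 5
Reactants: 8 3-methoxy-5-(4-methoxybenzyloxy)-2-(trimethylsilyl)phenyl N-isopropylcarbamate
Product: 10 3-methoxy-5-(4-methoxybenzyloxy)-2-(trimethylsilyl)phenyl trifluoromethanesulfonate, via silylphenol 9 (not isolated)
Conditions: DBU (1.5 equiv), Et2NH (1.2 equiv), MeCN, 40 °C; then PhNTf2 (1.5 equiv), rt
Reagents that add atoms: N-phenylbis(trifluoromethanesulfonimide), O=S(=O)(N(c1ccccc1)S(=O)(=O)C(F)(F)F)C(F)(F)F
Why: E1cB cleavage of the N–H carbamate (the isocyanate is trapped by Et2NH) and sulfonylation of the phenoxide with PhNTf2 in one pot; the medium is free of acid and fluoride, so the arylsilane and the PMB ether should survive.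

Step 6
Reactants: 10 3-methoxy-5-(4-methoxybenzyloxy)-2-(trimethylsilyl)phenyl trifluoromethanesulfonate; 11 dibenzyl malonate
Product: 13 benzyl 2-(2-benzyloxy-2-oxoethyl)-6-methoxy-4-(4-methoxybenzyloxy)benzoate, via aryne 12 (not isolated)
Conditions: KF (3 equiv), 18-crown-6 (3 equiv), 11 (2 equiv), THF, 0 °C to rt
Reagents that add atoms: none
Why: Fluoride attacks the trimethylsilyl group of 10 and triflate leaves, which gives the aryne 12. The potassium enolate of 11 adds to the aryne carbon remote from the methoxy group (the future C6'), so that the aryl anion develops on the future C1', beside the inductively withdrawing C2'–O bond. This anion closes onto one ester carbonyl in a four-membered 4-exo-trig addition, and the strained benzocyclobutenoxide fragments at once; the benzyloxycarbonyl group ends on C1', a benzyl arylacetate enolate is left on C6', and proton transfer from a further molecule of 11 carries the chain. The closest known reaction type is the acyl-alkylation of arynes, that is aryne insertion into the C–C sigma bond of malonates and beta-keto esters. No ring stays closed and no stereocentre is formed. The selectivity needed is the regiochemistry of nucleophilic addition to the unsymmetrical aryne; it is secured by the methoxy group next to the triple bond (aryne distortion and stabilisation of the ortho anion), while the PMB ether, meta to the attacked carbon, is nearly neutral. Insertion is favoured over plain arylation of 11 because capture of the ester by the ortho anion is intramolecular and the medium is aprotic. The two benzyl esters of 13 differ sharply in hindrance, which step 7 uses.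

Step 7
Reactants: 13 benzyl 2-(2-benzyloxy-2-oxoethyl)-6-methoxy-4-(4-methoxybenzyloxy)benzoate
Product: 14 2-[2-(benzyloxycarbonyl)-3-methoxy-5-(4-methoxybenzyloxy)phenyl]acetic acid
Conditions: LiOH·H2O (1.2 equiv), THF/H2O (3:1), 0 °C; then 1 M HCl to pH 3, 0 °C
Reagents that add atoms: lithium hydroxide, [Li+].[OH-]
Why: Saponification (acyl substitution by hydroxide) selective for the unhindered arylacetate; the benzoate ester is flanked by two ortho substituents and should resist hydroxide at 0 °C.

Step 8
Reactants: 14 2-[2-(benzyloxycarbonyl)-3-methoxy-5-(4-methoxybenzyloxy)phenyl]acetic acid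
Product: 15 benzyl 2-[2-(ethylsulfanyl)-2-oxoethyl]-6-methoxy-4-(4-methoxybenzyloxy)benzoate
Conditions: EtSH (3 equiv), DCC (1.2 equiv), DMAP (0.1 equiv), CH2Cl2, 0 °C to rt
Reagents that add atoms: ethanethiol, CCS
Why: Steglich-type thioesterification (carbodiimide activation, DMAP acyl transfer); the thiol is the only nucleophile present and the hindered benzyl ester is inert.

Step 9
Reactants: 15 benzyl 2-[2-(ethylsulfanyl)-2-oxoethyl]-6-methoxy-4-(4-methoxybenzyloxy)benzoate; 16 1-iodopentane
Product: 18 benzyl 2-methoxy-4-(4-methoxybenzyloxy)-6-(2-oxoheptyl)benzoate, via pentylzinc iodide 17 (not isolated)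
Conditions: 16, Zn dust (activated with BrCH2CH2Br, Me3SiCl), THF, 40 °C; then 15, PdCl2(PPh3)2 (5 mol %), toluene, rt
Reagents that add atoms: none
Why: Fukuyama coupling: zerovalent palladium inserts into the C(acyl)–S bond, transmetalation with the alkylzinc iodide and reductive elimination give the ketone. The organozinc should neither attack the benzyl ester nor add to the ketone formed.

Step 10
Reactants: 18 benzyl 2-methoxy-4-(4-methoxybenzyloxy)-6-(2-oxoheptyl)benzoate
Product: 19 benzyl 4-hydroxy-2-methoxy-6-(2-oxoheptyl)benzoate
Conditions: TFA/CH2Cl2 (1:9), anisole (5 equiv), 0 °C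
Reagents that add atoms: none
Why: Acidolysis of the aryl 4-methoxybenzyl ether (SN1 cleavage) with anisole as cation scavenger; the benzyl ester, the methyl ether and the ketone should tolerate brief cold TFA.

Step 11
Reactants: 20 methyl 2,4-dihydroxy-6-methylbenzoate
Product: 21 methyl 2,4-bis(benzyloxy)-6-methylbenzoate
Conditions: BnBr (2.5 equiv), K2CO3 (3 equiv), DMF, 60 °C
Reagents that add atoms: benzyl bromide, BrCc1ccccc1
Why: Williamson ether synthesis; excess halide and gentle heating bring the hydrogen-bonded 2-hydroxyl to react as well as the 4-hydroxyl.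

Step 12
Reactants: 21 methyl 2,4-bis(benzyloxy)-6-methylbenzoate; 22 N-methoxy-N-methylhexanamide
Product: 23 methyl 2,4-bis(benzyloxy)-6-(2-oxoheptyl)benzoate
Conditions: LiN(i-Pr)2 (1.2 equiv), THF, −78 °C; then 22 (1.2 equiv), −78 to −30 °C; aq. NH4Cl
Reagents that add atoms: none
Why: Lateral (benzylic) lithiation of an ortho-toluate and acylation with an N-methoxy-N-methylamide; the chelated tetrahedral adduct persists until work-up and prevents over-addition, and the hindered ester resists self-condensation.

Step 13
Reactants: 23 methyl 2,4-bis(benzyloxy)-6-(2-oxoheptyl)benzoate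
Product: 24 methyl 2,4-bis(benzyloxy)-6-[(2-pentyl-1,3-dioxolan-2-yl)methyl]benzoate
Conditions: Me3SiOCH2CH2OSiMe3 (2 equiv), Me3SiOTf (5 mol %), CH2Cl2, −78 to −20 °C; pyridine quench
Reagents that add atoms: 1,2-bis(trimethylsilyloxy)ethane, C[Si](C)(C)OCCO[Si](C)(C)C
Why: Silyl-triflate-catalysed ketalisation with the bis-silyl ether of ethylene glycol; cold aprotic conditions avoid the enol lactonisation to an isocoumarin that hot protic acid would invite.

Step 14
Reactants: 24 methyl 2,4-bis(benzyloxy)-6-[(2-pentyl-1,3-dioxolan-2-yl)methyl]benzoate
Product: 25 2,4-bis(benzyloxy)-6-[(2-pentyl-1,3-dioxolan-2-yl)methyl]benzoic acid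
Conditions: KOH (10 equiv), DMSO/H2O (4:1), 90 °C; then 1 M HCl to pH 4, 0 °C, EtOAc
Reagents that add atoms: potassium hydroxide, [K+].[OH-]
Why: Saponification of a doubly ortho-substituted benzoate needs hot KOH in aqueous DMSO; benzyl ethers and the ketal are stable to base, and acidification only to pH 4 in the cold should spare the ketal.

Step 15
Reactants: 25 2,4-bis(benzyloxy)-6-[(2-pentyl-1,3-dioxolan-2-yl)methyl]benzoic acid; 19 benzyl 4-hydroxy-2-methoxy-6-(2-oxoheptyl)benzoate
Product: 26 4-(benzyloxycarbonyl)-3-methoxy-5-(2-oxoheptyl)phenyl 2,4-bis(benzyloxy)-6-[(2-pentyl-1,3-dioxolan-2-yl)methyl]benzoate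
Conditions: 25 (1.2 equiv), DCC (1.5 equiv), DMAP (0.5 equiv), CH2Cl2, 0 °C to rt
Reagents that add atoms: none
Why: Steglich esterification (carbodiimide activation, DMAP acyl transfer); the ketal prevents enol lactonisation of the activated acid, and the C4' hydroxyl is the only free nucleophile in 19.

Step 16
Reactants: 26 4-(benzyloxycarbonyl)-3-methoxy-5-(2-oxoheptyl)phenyl 2,4-bis(benzyloxy)-6-[(2-pentyl-1,3-dioxolan-2-yl)methyl]benzoate
Product: 27 4-(benzyloxycarbonyl)-3-methoxy-5-(2-oxoheptyl)phenyl 2,4-bis(benzyloxy)-6-(2-oxoheptyl)benzoate
Conditions: 2 M HCl/THF (1:4), rt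
Reagents that add atoms: water, O
Why: Acid-catalysed ketal hydrolysis; dilute acid at room temperature should leave the aryl ester, the benzyl ester and the benzyl ethers intact.

Step 17
Reactants: 27 4-(benzyloxycarbonyl)-3-methoxy-5-(2-oxoheptyl)phenyl 2,4-bis(benzyloxy)-6-(2-oxoheptyl)benzoate
Product: 28 arthonioic acid
Conditions: H2 (1 atm), 10% Pd/C, EtOAc, rt
Reagents that add atoms: none
Why: Hydrogenolysis of two benzyl ethers and one benzyl ester over palladium on carbon under neutral conditions; the dialkyl ketones, the aryl ester and the methyl ether are not reduced, and no stereocentre is involved.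

## Compound list

1 | 5-methoxyresorcinol (5-methoxybenzene-1,3-diol) | COc1cc(O)cc(O)c1 | starting material
2 | 3-methoxy-5-(triisopropylsilyloxy)phenol | COc1cc(O)cc(O[Si](C(C)C)(C(C)C)C(C)C)c1 | intermediate
3 | 3-methoxy-5-(triisopropylsilyloxy)phenyl N-isopropylcarbamate | COc1cc(OC(=O)NC(C)C)cc(O[Si](C(C)C)(C(C)C)C(C)C)c1 | intermediate
4 | 3-methoxy-5-(triisopropylsilyloxy)phenyl N-(tert-butyldimethylsilyl)-N-isopropylcarbamate (formed in the flask, not isolated) | COc1cc(OC(=O)N(C(C)C)[Si](C)(C)C(C)(C)C)cc(O[Si](C(C)C)(C(C)C)C(C)C)c1 | intermediate
5 | 3-methoxy-5-(triisopropylsilyloxy)-2-(trimethylsilyl)phenyl N-(tert-butyldimethylsilyl)-N-isopropylcarbamate (formed in the flask, not isolated) | COc1cc(O[Si](C(C)C)(C(C)C)C(C)C)cc(OC(=O)N(C(C)C)[Si](C)(C)C(C)(C)C)c1[Si](C)(C)C | intermediate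
6 | 3-methoxy-5-(triisopropylsilyloxy)-2-(trimethylsilyl)phenyl N-isopropylcarbamate | COc1cc(O[Si](C(C)C)(C(C)C)C(C)C)cc(OC(=O)NC(C)C)c1[Si](C)(C)C | intermediate
7 | tetrabutylammonium 3-[(isopropylcarbamoyl)oxy]-5-methoxy-4-(trimethylsilyl)phenoxide (formed in the flask, not isolated) | COc1cc([O-])cc(OC(=O)NC(C)C)c1[Si](C)(C)C.CCCC[N+](CCCC)(CCCC)CCCC | intermediate
8 | 3-methoxy-5-(4-methoxybenzyloxy)-2-(trimethylsilyl)phenyl N-isopropylcarbamate | COc1ccc(COc2cc(OC)c([Si](C)(C)C)c(OC(=O)NC(C)C)c2)cc1 | intermediate
9 | 3-methoxy-5-(4-methoxybenzyloxy)-2-(trimethylsilyl)phenol (formed in the flask as its amidinium phenoxide, not isolated) | COc1ccc(COc2cc(O)c([Si](C)(C)C)c(OC)c2)cc1 | intermediate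
10 | 3-methoxy-5-(4-methoxybenzyloxy)-2-(trimethylsilyl)phenyl trifluoromethanesulfonate | COc1ccc(COc2cc(OC)c([Si](C)(C)C)c(OS(=O)(=O)C(F)(F)F)c2)cc1 | intermediate
11 | dibenzyl malonate | O=C(CC(=O)OCc1ccccc1)OCc1ccccc1 | starting material
12 | 3-methoxy-5-(4-methoxybenzyloxy)benzyne (formed in the flask, not isolated) | COC1=CC(OCc2ccc(OC)cc2)=CC#C1 | intermediate
13 | benzyl 2-(2-benzyloxy-2-oxoethyl)-6-methoxy-4-(4-methoxybenzyloxy)benzoate | COc1ccc(COc2cc(OC)c(C(=O)OCc3ccccc3)c(CC(=O)OCc3ccccc3)c2)cc1 | intermediate
14 | 2-[2-(benzyloxycarbonyl)-3-methoxy-5-(4-methoxybenzyloxy)phenyl]acetic acid | COc1ccc(COc2cc(OC)c(C(=O)OCc3ccccc3)c(CC(=O)O)c2)cc1 | intermediate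
15 | benzyl 2-[2-(ethylsulfanyl)-2-oxoethyl]-6-methoxy-4-(4-methoxybenzyloxy)benzoate | CCSC(=O)Cc1cc(OCc2ccc(OC)cc2)cc(OC)c1C(=O)OCc1ccccc1 | intermediate
16 | 1-iodopentane | CCCCCI | starting material
17 | pentylzinc iodide, C5H11ZnI (formed in the flask, not isolated) | CCCCC[Zn]I | intermediate
18 | benzyl 2-methoxy-4-(4-methoxybenzyloxy)-6-(2-oxoheptyl)benzoate | CCCCCC(=O)Cc1cc(OCc2ccc(OC)cc2)cc(OC)c1C(=O)OCc1ccccc1 | intermediate
19 | benzyl 4-hydroxy-2-methoxy-6-(2-oxoheptyl)benzoate | CCCCCC(=O)Cc1cc(O)cc(OC)c1C(=O)OCc1ccccc1 | intermediate
20 | methyl 2,4-dihydroxy-6-methylbenzoate | COC(=O)c1c(C)cc(O)cc1O | starting material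
21 | methyl 2,4-bis(benzyloxy)-6-methylbenzoate | COC(=O)c1c(C)cc(OCc2ccccc2)cc1OCc1ccccc1 | intermediate
22 | N-methoxy-N-methylhexanamide | CCCCCC(=O)N(C)OC | starting material
23 | methyl 2,4-bis(benzyloxy)-6-(2-oxoheptyl)benzoate | CCCCCC(=O)Cc1cc(OCc2ccccc2)cc(OCc2ccccc2)c1C(=O)OC | intermediate
24 | methyl 2,4-bis(benzyloxy)-6-[(2-pentyl-1,3-dioxolan-2-yl)methyl]benzoate | CCCCCC1(Cc2cc(OCc3ccccc3)cc(OCc3ccccc3)c2C(=O)OC)OCCO1 | intermediate
25 | 2,4-bis(benzyloxy)-6-[(2-pentyl-1,3-dioxolan-2-yl)methyl]benzoic acid | CCCCCC1(Cc2cc(OCc3ccccc3)cc(OCc3ccccc3)c2C(=O)O)OCCO1 | intermediate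
26 | 4-(benzyloxycarbonyl)-3-methoxy-5-(2-oxoheptyl)phenyl 2,4-bis(benzyloxy)-6-[(2-pentyl-1,3-dioxolan-2-yl)methyl]benzoate | CCCCCC1(Cc2cc(OCc3ccccc3)cc(OCc3ccccc3)c2C(=O)Oc2cc(CC(=O)CCCCC)c(C(=O)OCc3ccccc3)c(OC)c2)OCCO1 | intermediate
27 | 4-(benzyloxycarbonyl)-3-methoxy-5-(2-oxoheptyl)phenyl 2,4-bis(benzyloxy)-6-(2-oxoheptyl)benzoate | CCCCCC(=O)Cc1cc(OCc2ccccc2)cc(OCc2ccccc2)c1C(=O)Oc1cc(CC(=O)CCCCC)c(C(=O)OCc2ccccc2)c(OC)c1 | intermediate
28 | arthonioic acid, 4-{[2,4-dihydroxy-6-(2-oxoheptyl)benzoyl]oxy}-2-methoxy-6-(2-oxoheptyl)benzoic acid | CCCCCC(=O)Cc1cc(O)cc(O)c1C(=O)Oc1cc(CC(=O)CCCCC)c(C(=O)O)c(OC)c1 | target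

## Step count and least certain steps

Total step count: 17. Longest linear sequence: 13 steps (steps 1 to 10, then 15 to 17, starting from 1); the ring A branch (steps 11 to 14) joins at step 15.

**Step 6 (key step).** The most likely failure is protonation of the ortho aryl anion before it closes onto the ester carbonyl, which would give plain arylation of the malonate. An ester is a weaker internal electrophile than a ketone, and the malonate C–H is an available proton source. A second arylation of the product enolate and some leakage of regiocontrol in the addition to the aryne are further possibilities. The fallback gives up the aryne and builds the same ring B ketone by lateral acylation. It sets out from 20 and comes back at 18: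
- selective alkylation of the non-chelated 4-hydroxyl of 20 (PMBCl, K2CO3, acetone) gives methyl 2-hydroxy-4-(4-methoxybenzyloxy)-6-methylbenzoate F1;
- methylation of the chelated hydroxyl (MeI, K2CO3, DMF) gives methyl 2-methoxy-4-(4-methoxybenzyloxy)-6-methylbenzoate F2;
- saponification (KOH, aqueous DMSO, heat) gives 2-methoxy-4-(4-methoxybenzyloxy)-6-methylbenzoic acid F3;
- benzylation (BnBr, K2CO3, DMF) gives benzyl 2-methoxy-4-(4-methoxybenzyloxy)-6-methylbenzoate F4;
- lateral lithiation with LiN(i-Pr)2 and acylation with 22 then give 18.

**Step 4.** Base-induced elimination of the N–H carbamate to the isocyanate may compete once fluoride and phenoxide are present, and fluoride may attack the aryl–silicon bond (ipso-desilylation) if the exposure is long. The fallback sets out from 6 and comes back at 8. Desilylation under buffered conditions (TBAF/AcOH, THF, 0 °C) gives the isolated phenol 5-hydroxy-3-methoxy-2-(trimethylsilyl)phenyl N-isopropylcarbamate F5. A Mitsunobu etherification with 4-methoxybenzyl alcohol (PPh3, diisopropyl azodicarboxylate, THF) then forms 8 under neutral conditions instead of by phenoxide alkylation.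

**Step 15.** Acyl transfer from the doubly ortho-substituted activated acid may be slow, which gives time for rearrangement to the N-acylurea or for participation of a ketal oxygen at the activated carboxyl. The fallback sets out from 25 and comes back at 26. The acid is converted under neutral conditions with 1-chloro-N,N,2-trimethylprop-1-en-1-amine (CH2Cl2, 0 °C) into 2,4-bis(benzyloxy)-6-[(2-pentyl-1,3-dioxolan-2-yl)methyl]benzoyl chloride F6. This preformed acyl chloride is used at once to acylate 19 (Et3N, DMAP, CH2Cl2, 0 °C).

**Step 16.** Once the ring A ketone is free, its enol may attack the neighbouring aryl ester (enol lactonisation with expulsion of the ring B phenol); slow hydrolysis of the hindered ketal would call for stronger acid and raise that risk. The fallback reverses the order of the last two operations. It sets out from 26 and comes back at 28. Hydrogenolysis (H2, Pd/C, EtOAc) first gives 4-({2,4-dihydroxy-6-[(2-pentyl-1,3-dioxolan-2-yl)methyl]benzoyl}oxy)-2-methoxy-6-(2-oxoheptyl)benzoic acid F7, in which the free 2-hydroxyl is hydrogen-bonded to the depside carbonyl and lowers its electrophilicity. The ketal is then hydrolysed with 80% aqueous acetic acid at rt.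

## Further compounds

F1 | step 6 | methyl 2-hydroxy-4-(4-methoxybenzyloxy)-6-methylbenzoate | COC(=O)c1c(C)cc(OCc2ccc(OC)cc2)cc1O
F2 | step 6 | methyl 2-methoxy-4-(4-methoxybenzyloxy)-6-methylbenzoate | COC(=O)c1c(C)cc(OCc2ccc(OC)cc2)cc1OC
F3 | step 6 | 2-methoxy-4-(4-methoxybenzyloxy)-6-methylbenzoic acid | Cc1cc(OCc2ccc(OC)cc2)cc(OC)c1C(=O)O
F4 | step 6 | benzyl 2-methoxy-4-(4-methoxybenzyloxy)-6-methylbenzoate | Cc1cc(OCc2ccc(OC)cc2)cc(OC)c1C(=O)OCc1ccccc1
F5 | step 4 | 5-hydroxy-3-methoxy-2-(trimethylsilyl)phenyl N-isopropylcarbamate | COc1cc(O)cc(OC(=O)NC(C)C)c1[Si](C)(C)C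
F6 | step 15 | 2,4-bis(benzyloxy)-6-[(2-pentyl-1,3-dioxolan-2-yl)methyl]benzoyl chloride | CCCCCC1(Cc2cc(OCc3ccccc3)cc(OCc3ccccc3)c2C(=O)Cl)OCCO1
F7 | step 16 | 4-({2,4-dihydroxy-6-[(2-pentyl-1,3-dioxolan-2-yl)methyl]benzoyl}oxy)-2-methoxy-6-(2-oxoheptyl)benzoic acid | CCCCCC1(Cc2cc(O)cc(O)c2C(=O)Oc2cc(CC(=O)CCCCC)c(C(=O)O)c(OC)c2)OCCO1
A1 | alternative 1 | benzyl 4-hydroxy-2-methoxy-6-[(2-pentyl-1,3-dioxolan-2-yl)methyl]benzoate | CCCCCC1(OCCO1)Cc1cc(O)cc(OC)c1C(=O)OCc1ccccc1
A2 | alternative 1 | benzyl 4-(2-pentyl-1,3-dioxolan-2-yl)but-2-ynoate | CCCCCC1(CC#CC(=O)OCc2ccccc2)OCCO1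
A3 | alternative 1 | 1,1-dimethoxy-3-(trimethylsilyloxy)buta-1,3-diene | COC(OC)=CC(=C)O[Si](C)(C)C
A4 | alternative 2 | 4-(benzyloxycarbonyl)-3-methoxy-5-[(2-pentyl-1,3-dioxolan-2-yl)methyl]phenyl 2,4-bis(benzyloxy)-6-[(2-pentyl-1,3-dioxolan-2-yl)methyl]benzoate | CCCCCC1(OCCO1)Cc1cc(OCc2ccccc2)cc(OCc2ccccc2)c1C(=O)Oc1cc(CC2(CCCCC)OCCO2)c(C(=O)OCc2ccccc2)c(OC)c1
A5 | alternative 2 | 2-{[3,5-bis(benzyloxy)-2-iodophenyl]methyl}-2-pentyl-1,3-dioxolane | CCCCCC1(Cc2cc(OCc3ccccc3)cc(OCc3ccccc3)c2I)OCCO1
A6 | alternative 2 | carbon monoxide | [C-]#[O+]
A7 | alternative 3 | 4-(benzyloxycarbonyl)-3-methoxy-5-[(2-pentyl-1,3-dioxolan-2-yl)methyl]phenyl 2,4-dihydroxy-6-[(2-pentyl-1,3-dioxolan-2-yl)methyl]benzoate | CCCCCC1(OCCO1)Cc1cc(O)cc(O)c1C(=O)Oc1cc(CC2(CCCCC)OCCO2)c(C(=O)OCc2ccccc2)c(OC)c1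
A8 | alternative 3 | 4-(benzyloxycarbonyl)-3-methoxy-5-[(2-pentyl-1,3-dioxolan-2-yl)methyl]phenyl 3,5,7-trioxo-8-(2-pentyl-1,3-dioxolan-2-yl)octanoate | CCCCCC1(CC(=O)CC(=O)CC(=O)CC(=O)Oc2cc(CC3(CCCCC)OCCO3)c(C(=O)OCc3ccccc3)c(OC)c2)OCCO1
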